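Everything rests on cutting the bond between the diaryl ether oxygen and ring C (the catechol-type ring). In the target, the ring C hydroxyl sits on the carbon adjacent to that ether carbon. It is therefore carried as a formyl group, which activates a fluorine on the ether carbon towards SNAr and is later exchanged for OH by peracid oxidation. In a single operation the phenoxide of ring D (the para-phenylene) displaces this fluoride and closes the 18-membered ring. The precursor is an open-chain 3-methoxydibenzofuran (rings A and B) bearing a 4-hydroxyphenethyl arm at C1 and a 3-fluoro-4-formylphenethyl arm at C7, that is one free phenol and one activated C–F bond.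

Key step: step 10

Remarks on the chemistry
- Assumption: the target has no stereocentre and no alkene. The E-alkenes made on the way are erased by hydrogenation, and conformational chirality of the macrocycle is not addressed.
- Ring B carries chlorine as the handle for the ring C arm. A core with formyl groups at both C1 and C7 could not be elaborated selectively with two different partners, so only one aldehyde is present at any time.
- Both methoxy groups of the biaryl are meta to the formyl group, so no chelation-controlled mono-demethylation is available. Both are cleaved, only the oxygen ortho to the biaryl bond can cyclise, and the other oxygen is methylated again in the same pot.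
- A single hydrogenation late in the route saturates both bridges and frees the ring D phenol, so no free phenol is carried through the palladium couplings.

Step 1
Reactants: 1 2-bromo-3,5-dimethoxybenzaldehyde; 2 (4-chloro-2-fluorophenyl)boronic acid
Product: 3 4'-chloro-2'-fluoro-4,6-dimethoxybiphenyl-2-carbaldehyde
Conditions: Pd(PPh3)4 (5 mol %), K2CO3, 1,4-dioxane–H2O, 90 °C
Reagents that add atoms: none
Why: Suzuki–Miyaura coupling, in which the ortho formyl group speeds insertion of zerovalent palladium into the hindered C–Br bond while the C–Cl and C–F bonds stay untouched with a triphenylphosphine catalyst.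

Step 2
Reactants: 3 4'-chloro-2'-fluoro-4,6-dimethoxybiphenyl-2-carbaldehyde
Product: 4 4'-chloro-2'-fluoro-4,6-dihydroxybiphenyl-2-carbaldehyde
Conditions: BBr3 (excess), CH2Cl2, −78 °C to rt; H2O quench
Reagents that add atoms: none
Why: Lewis-acid aryl methyl ether cleavage removes both methyl groups at once, so no choice between two electronically similar methoxy groups is needed, and the aldehyde, C–Cl and C–F bonds survive.

Step 3
Reactants: 4 4'-chloro-2'-fluoro-4,6-dihydroxybiphenyl-2-carbaldehyde
Product: 6 7-chloro-3-methoxydibenzofuran-1-carbaldehyde, via 7-chloro-3-hydroxydibenzofuran-1-carbaldehyde 5 (not isolated)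
Conditions: K2CO3, DMF, 130 °C; then MeI, rt
Reagents that add atoms: iodomethane (MeI), CI
Why: Intramolecular SNAr of a 2'-fluorobiphenyl-2-olate is a standard dibenzofuran synthesis that needs no activating group because a five-membered ring is closed; only the oxygen ortho to the biaryl bond can reach the C–F carbon, and the remaining phenoxide is then capped by Williamson methylation.

Step 4
Reactants: 7 4-(benzyloxy)benzyl chloride
Product: 8 diethyl [4-(benzyloxy)benzyl]phosphonate
Conditions: P(OEt)3 (neat), 150 °C
Reagents that add atoms: triethyl phosphite, CCOP(OCC)OCC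
Why: Michaelis–Arbuzov reaction of a reactive, electron-rich benzylic chloride.

Step 5
Reactants: 6 7-chloro-3-methoxydibenzofuran-1-carbaldehyde; 8 diethyl [4-(benzyloxy)benzyl]phosphonate
Product: 9 1-{(E)-2-[4-(benzyloxy)phenyl]ethenyl}-7-chloro-3-methoxydibenzofuran
Conditions: KOtBu, THF, 0 °C to rt
Reagents that add atoms: none
Why: Horner–Wadsworth–Emmons olefination of the only aldehyde present should give the E-stilbene, whose geometry is irrelevant because it is hydrogenated later.

Step 6
Reactants: 9 1-{(E)-2-[4-(benzyloxy)phenyl]ethenyl}-7-chloro-3-methoxydibenzofuran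
Product: 10 1-{(E)-2-[4-(benzyloxy)phenyl]ethenyl}-7-ethenyl-3-methoxydibenzofuran
Conditions: vinylboronic acid pinacol ester, Pd(OAc)2, SPhos, K3PO4, 1,4-dioxane–H2O, 90 °C
Reagents that add atoms: vinylboronic acid pinacol ester, C=CB1OC(C)(C)C(C)(C)O1
Why: Suzuki–Miyaura vinylation of an unactivated aryl chloride is enabled by the electron-rich biaryl phosphine, and the internal stilbene and the benzyl ether are spectators.

Step 7
Reactants: 11 4-bromo-2-fluorobenzaldehyde
Product: 12 2-(4-bromo-2-fluorophenyl)-1,3-dioxolane
Conditions: ethylene glycol, TsOH·H2O (cat.), toluene, Dean–Stark trap, reflux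
Reagents that add atoms: ethylene glycol, OCCO
Why: Acid-catalysed acetalisation with azeotropic removal of water masks the formyl group against the later hydrogenation.

Step 8
Reactants: 10 1-{(E)-2-[4-(benzyloxy)phenyl]ethenyl}-7-ethenyl-3-methoxydibenzofuran; 12 2-(4-bromo-2-fluorophenyl)-1,3-dioxolane
Product: 13 1-{(E)-2-[4-(benzyloxy)phenyl]ethenyl}-7-{(E)-2-[4-(1,3-dioxolan-2-yl)-3-fluorophenyl]ethenyl}-3-methoxydibenzofuran
Conditions: Pd(OAc)2, P(o-tol)3, K2CO3, DMF, 100 °C
Reagents that add atoms: none
Why: Mizoroki–Heck arylation takes place at the terminal carbon of the monosubstituted styrene far faster than at the 1,2-disubstituted stilbene and gives the E-alkene, while the acetal is stable in the basic medium.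

Step 9
Reactants: 13 1-{(E)-2-[4-(benzyloxy)phenyl]ethenyl}-7-{(E)-2-[4-(1,3-dioxolan-2-yl)-3-fluorophenyl]ethenyl}-3-methoxydibenzofuran
Product: 15 2-fluoro-4-(2-{1-[2-(4-hydroxyphenyl)ethyl]-3-methoxydibenzofuran-7-yl}ethyl)benzaldehyde (seco fluoroaldehyde phenol), via saturated phenol acetal 14 (not isolated)
Conditions: H2 (1 atm), 10% Pd/C, EtOAc–EtOH, Et3N (1 vol %), rt; filter, evaporate; then 1 M HCl, THF, rt
Reagents that add atoms: water, O
Why: Heterogeneous catalytic hydrogenation saturates both stilbene double bonds and hydrogenolyses the phenolic benzyl ether in one operation while the amine-buffered medium keeps the dioxolane and the C–F bond intact, and mild aqueous acid then hydrolyses the acetal.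

Step 10
Reactants: 15 2-fluoro-4-(2-{1-[2-(4-hydroxyphenyl)ethyl]-3-methoxydibenzofuran-7-yl}ethyl)benzaldehyde
Product: 16 macrocyclic ring C aldehyde (asterelin A skeleton with OMe at dibenzofuran C3 and CHO in place of the ring C hydroxyl)
Conditions: Cs2CO3 (5 equiv), dry DMSO (about 2 mM final), syringe-pump addition of 15 over 12 h, 90–100 °C
Reagents that add atoms: none
Why: Cs2CO3 deprotonates the only phenol, the ring D phenoxide adds to the fluorine-bearing carbon of ring C, the negative charge of the resulting Meisenheimer adduct is spread onto the ortho formyl oxygen, and expulsion of fluoride rearomatises ring C (addition–elimination). The closest known reactions are the diaryl ether synthesis from phenols and 2-fluorobenzaldehydes and the SNAr macroetherification of phenoxides onto ortho-activated aryl fluorides in cyclophane-type natural products. One ring is closed, the 18-membered macrocycle, by end-to-end O–C(aryl) bond formation between the termini of the two arylethyl arms that hang from C1 and C7 of the dibenzofuran. No stereocentre is formed. Site selectivity is settled by the substrate, since 15 has a single acidic OH (the ring A oxygen is a methyl ether) and a single activated C–F bond, so only ring closure against chain growth must be won, which slow addition into a hot dilute suspension of the base should secure. DMSO is chosen over amide solvents because dimethylamine from their slow breakdown would compete for the C–F carbon during the long addition, and the aldehyde, lacking alpha hydrogens, tolerates carbonate.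

Step 11
Reactants: 16 macrocyclic ring C aldehyde
Product: 18 O-methylasterelin A (ring A methyl ether with free ring C hydroxyl), via ring C aryl formate 17 (not isolated)
Conditions: mCPBA, CH2Cl2, 0 °C to rt; wash (aq. Na2S2O3, aq. NaHCO3), evaporate; then MeOH, K2CO3 (cat.), rt
Reagents that add atoms: meta-chloroperoxybenzoic acid (mCPBA), OOC(=O)c1cccc(Cl)c1
Why: Baeyer–Villiger (Dakin-type) oxidation, in which the ring C aryl group, made electron-rich by its ortho aryloxy and para alkyl substituents, migrates to oxygen in the Criegee adduct in preference to hydride, and the labile aryl formate is then methanolysed.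

Step 12
Reactants: 18 O-methylasterelin A
Product: 19 asterelin A
Conditions: BBr3, CH2Cl2, −78 °C to 0 °C; H2O quench
Reagents that add atoms: none
Why: BBr3 ether cleavage proceeds by bromide attack at the methyl carbon, whereas the diaryl ether and dibenzofuran C–O bonds offer no sp3 carbon and remain intact.

Compound list
1 | 2-bromo-3,5-dimethoxybenzaldehyde | COc1cc(OC)c(Br)c(C=O)c1 | starting material
2 | (4-chloro-2-fluorophenyl)boronic acid | OB(O)c1ccc(Cl)cc1F | starting material
3 | 4'-chloro-2'-fluoro-4,6-dimethoxybiphenyl-2-carbaldehyde | COc1cc(OC)c(-c2ccc(Cl)cc2F)c(C=O)c1 | intermediate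
4 | 4'-chloro-2'-fluoro-4,6-dihydroxybiphenyl-2-carbaldehyde | Oc1cc(O)c(-c2ccc(Cl)cc2F)c(C=O)c1 | intermediate
5 | 7-chloro-3-hydroxydibenzofuran-1-carbaldehyde (present as its potassium phenoxide, not isolated) | Oc1cc(C=O)c2c(c1)oc1cc(Cl)ccc12 | intermediate
6 | 7-chloro-3-methoxydibenzofuran-1-carbaldehyde | COc1cc(C=O)c2c(c1)oc1cc(Cl)ccc12 | intermediate
7 | 4-(benzyloxy)benzyl chloride | ClCc1ccc(OCc2ccccc2)cc1 | starting material
8 | diethyl [4-(benzyloxy)benzyl]phosphonate | CCOP(=O)(Cc1ccc(OCc2ccccc2)cc1)OCC | intermediate
9 | 1-{(E)-2-[4-(benzyloxy)phenyl]ethenyl}-7-chloro-3-methoxydibenzofuran | COc1cc(/C=C/c2ccc(OCc3ccccc3)cc2)c2c(c1)oc1cc(Cl)ccc12 | intermediate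
10 | 1-{(E)-2-[4-(benzyloxy)phenyl]ethenyl}-7-ethenyl-3-methoxydibenzofuran | COc1cc(/C=C/c2ccc(OCc3ccccc3)cc2)c2c(c1)oc1cc(C=C)ccc12 | intermediate
11 | 4-bromo-2-fluorobenzaldehyde | O=Cc1ccc(Br)cc1F | starting material
12 | 2-(4-bromo-2-fluorophenyl)-1,3-dioxolane | Fc1cc(Br)ccc1C1OCCO1 | intermediate
13 | 1-{(E)-2-[4-(benzyloxy)phenyl]ethenyl}-7-{(E)-2-[4-(1,3-dioxolan-2-yl)-3-fluorophenyl]ethenyl}-3-methoxydibenzofuran | COc1cc(/C=C/c2ccc(OCc3ccccc3)cc2)c2c(c1)oc1cc(/C=C/c3ccc(C4OCCO4)c(F)c3)ccc12 | intermediate
14 | 4-[2-(7-{2-[4-(1,3-dioxolan-2-yl)-3-fluorophenyl]ethyl}-3-methoxydibenzofuran-1-yl)ethyl]phenol (not isolated) | COc1cc(CCc2ccc(O)cc2)c2c(c1)oc1cc(CCc3ccc(C4OCCO4)c(F)c3)ccc12 | intermediate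
15 | 2-fluoro-4-(2-{1-[2-(4-hydroxyphenyl)ethyl]-3-methoxydibenzofuran-7-yl}ethyl)benzaldehyde (seco fluoroaldehyde phenol) | COc1cc(CCc2ccc(O)cc2)c2c(c1)oc1cc(CCc3ccc(C=O)c(F)c3)ccc12 | intermediate
16 | macrocyclic ring C aldehyde | COc1cc2c3c(c1)oc1cc(ccc13)CCc1ccc(C=O)c(c1)Oc1ccc(cc1)CC2 | intermediate
17 | macrocyclic ring C aryl formate (not isolated) | COc1cc2c3c(c1)oc1cc(ccc13)CCc1ccc(OC=O)c(c1)Oc1ccc(cc1)CC2 | intermediate
18 | O-methylasterelin A | COc1cc2c3c(c1)oc1cc(ccc13)CCc1ccc(O)c(c1)Oc1ccc(cc1)CC2 | intermediate
19 | asterelin A | Oc1cc2c3c(c1)oc1cc(ccc13)CCc1ccc(O)c(c1)Oc1ccc(cc1)CC2 | target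

Total step count: 12.
Longest linear sequence: 10 steps (1, 2, 3, 5, 6, 8, 9, 10, 11, 12).

Steps most likely to fail

Step 10 (macrocyclic SNAr).
- **What may go wrong:** Intermolecular etherification (chain growth) may outrun ring closure. The flat dibenzofuran stiffens the chain, and a formyl group activates the C–F carbon only moderately, so long heating is needed.
- **Fallback:** The ether bond is closed by copper-mediated Ullmann coupling on a ring C that already carries its oxygen. This needs no activating group and makes the peracid step unnecessary. It sets out from 10. Heck coupling with commercial 2-bromo-4-iodoanisole (COc1ccc(I)cc1Br; Pd(OAc)2, K2CO3, n-Bu4NBr, DMF, 70 °C, reaction at the C–I bond only) should give the bromo bis-stilbene F1. Diimide reduction (TsNHNH2, NaOAc, THF–H2O, reflux) saturates both alkenes without touching the C–Br bond or the benzyl ether and gives the saturated bromo benzyl ether F2. BCl3 with pentamethylbenzene (CH2Cl2, −78 °C) removes the benzyl group selectively and gives the bromo phenol F3. Ullmann macrocyclisation (CuO, K2CO3, pyridine, reflux, high dilution) gives di-O-methylasterelin A F4. BBr3 (CH2Cl2) then cleaves both methyl ethers, and the route is rejoined at 19.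

Step 11 (Baeyer–Villiger oxidation of the aldehyde).
- **What may go wrong:** Hydride migration may replace aryl migration in the Criegee adduct, so that the formyl carbon is merely oxidised and not excised. Slow peracid attack on the electron-rich ring A is a second possibility.
- **Fallback:** The migrating hydrogen is removed from the competition by going through the methyl ketone. It sets out from 16. MeMgBr (THF, 0 °C) gives the racemic ring C carbinol F5, and MnO2 (CH2Cl2, rt) gives the ring C methyl ketone F6. mCPBA with CF3CO2H (CH2Cl2, rt) gives the ring C acetate F7, because the aryl group now competes only with methyl. K2CO3 in MeOH cleaves the acetate, and the route is rejoined at 18.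

Step 9 (one-pot hydrogenation and debenzylation beside the acetal).
- **What may go wrong:** The benzylic acetal may be lost by hydrogenolysis or premature hydrolysis, followed by over-reduction at the formyl carbon. The benzyl group may also be lost incompletely in the amine-buffered medium.
- **Fallback:** The tasks are separated and the metal catalyst is avoided. It sets out from 13. Diimide reduction (TsNHNH2, NaOAc, THF–H2O, reflux) gives the saturated benzyl ether acetal F8. BCl3 with pentamethylbenzene (CH2Cl2, −78 °C), followed by 1 M HCl in THF, removes the benzyl group and the dioxolane while the aryl methyl ether stays. The route is rejoined at 15.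

Further compounds
F1 | step 10 | 1-{(E)-2-[4-(benzyloxy)phenyl]ethenyl}-7-[(E)-2-(3-bromo-4-methoxyphenyl)ethenyl]-3-methoxydibenzofuran | COc1cc(/C=C/c2ccc(OCc3ccccc3)cc2)c2c(c1)oc1cc(/C=C/c3ccc(OC)c(Br)c3)ccc12
F2 | step 10 | 1-{2-[4-(benzyloxy)phenyl]ethyl}-7-[2-(3-bromo-4-methoxyphenyl)ethyl]-3-methoxydibenzofuran | COc1cc(CCc2ccc(OCc3ccccc3)cc2)c2c(c1)oc1cc(CCc3ccc(OC)c(Br)c3)ccc12
F3 | step 10 | 4-(2-{7-[2-(3-bromo-4-methoxyphenyl)ethyl]-3-methoxydibenzofuran-1-yl}ethyl)phenol | COc1cc(CCc2ccc(O)cc2)c2c(c1)oc1cc(CCc3ccc(OC)c(Br)c3)ccc12
F4 | step 10 | di-O-methylasterelin A | COc1cc2c3c(c1)oc1cc(ccc13)CCc1ccc(OC)c(c1)Oc1ccc(cc1)CC2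
F5 | step 11 | macrocyclic ring C 1-hydroxyethyl compound (racemic) | COc1cc2c3c(c1)oc1cc(ccc13)CCc1ccc(C(C)O)c(c1)Oc1ccc(cc1)CC2
F6 | step 11 | macrocyclic ring C methyl ketone | COc1cc2c3c(c1)oc1cc(ccc13)CCc1ccc(C(C)=O)c(c1)Oc1ccc(cc1)CC2
F7 | step 11 | macrocyclic ring C acetate | COc1cc2c3c(c1)oc1cc(ccc13)CCc1ccc(OC(C)=O)c(c1)Oc1ccc(cc1)CC2
F8 | step 9 | 1-{2-[4-(benzyloxy)phenyl]ethyl}-7-{2-[4-(1,3-dioxolan-2-yl)-3-fluorophenyl]ethyl}-3-methoxydibenzofuran | COc1cc(CCc2ccc(OCc3ccccc3)cc2)c2c(c1)oc1cc(CCc3ccc(C4OCCO4)c(F)c3)ccc12
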